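Of the substrate charged to the north-east run, 32.8% is left at 8.00 h and 4.6% stands as target, so 62.6% of the charge sits in neither entry. We keep a ledger of substrate, the limiting reagent in that run, with three entries: still present, target, and target that has reacted on with partner.

| flask | substrate | partner | free catalyst | remark | time |
|---|---|---|---|---|---|
| west | 12 mM | 3.8 mM | 6 µM | run made earlier |  |
| north-east | 12 mM | 65 mM | 6 µM | run made earlier |  |
| north | 12 mM | 21.6 mM | 5.7 µM | run made earlier |  |
| ash | 12 mM | 21.6 mM | 6.0 µM |  | 10 h |
| elm | 6.0 mM | 60.0 mM | 6.0 µM |  | 10 h |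
| larch | 3.0 mM | 80.0 mM | 10 µM |  | 10 h |
| oak | 25 mM | 60.0 mM | 10 µM |  | 10 h |
| birch | 12 mM | 5.00 mM | 10 µM |  | 10 h |

| run | time / h | target / % | substrate / % |
|---|---|---|---|
| west | 2.00 | 9.5 | 91.6 |
| west | 4.00 | 13.0 | 85.0 |
| west | 5.00 | 14.1 | 84.4 |
| west | 8.00 | 17.6 | 80.0 |
| north-east | 0.500 | 4.4 | 92.5 |
| north-east | 1.33 | 10.2 | 83.7 |
| north-east | 3.00 | 8.6 | 64.6 |
| north-east | 8.00 | 4.6 | 32.8 |
| north | 0.833 | 7.3 | 91.4 |
| north | 2.50 | 15.6 | 75.7 |
| north | 5.00 | 20.6 | 57.8 |
| north | 8.00 | 23.2 | 41.6 |

(readings scatter by 1 percentage point)

- the analysis behind the earlier runs scatters by 1 percentage point, standard deviation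

1. the flasks by amount of target, in percent of the substrate charged, highest first, at 10 h (ash / elm / larch / oak / birch)
2. the amount of target, in percent of the substrate charged of the flask you put first, at 10 h
3. the amount of target, in percent of the substrate charged of the flask you put last, at 10 h

In the north-east run, from 3.00 h to 8.00 h, the substrate falls by 32 percentage points and the target by 4 points, so the third entry gains 36 points. Target averages 6.60% over that window. So we read a leak rate, the fraction of the target present that passes on per hour, of 1.08 h⁻¹ at 65 mM of partner. We assume it is proportional to c(partner), which makes it pseudo-first-order while c(partner) holds. The same window gives a making rate of 0.136 h⁻¹. If both rates hold steady and the leak is the larger, c(target)/c(substrate) settles at making rate over leak minus making rate.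

Scaled to its charge of partner, the leak gives a target in birch a lifetime of 12.0 h, longer than the run. At their charges of partner we reckon the leak in ash at 0.361 h⁻¹, in elm and oak at 1.00 h⁻¹, and in larch at 1.34 h⁻¹, the largest. Oak carries more substrate per partner than elm, so we expect its partner, and with it its leak, to fall further. Our order is therefore birch, ash, oak, elm, larch. For elm, taking the making rate of the north-east run, we reckon 25.8% of substrate left and 4.04% of target.

The forecast gives birch > ash > oak > elm > larch, with 27% for the first flask and 1% for the last, and calls birch “partner-starved, which protects target”.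

The flasks give birch > ash > oak > elm > larch, with 29.6% at the top and 0.805% at the bottom.

    partner + free catalyst → catalyst intermediate A (k = 11.0 M⁻¹ s⁻¹)
    substrate + catalyst intermediate A → catalyst intermediate B (k = 13.0 M⁻¹ s⁻¹)
    catalyst intermediate B → free catalyst + target (k = 0.240 s⁻¹)
    partner + target → over-reaction product (k = 0.00490 M⁻¹ s⁻¹)
    partner + catalyst intermediate B → spent catalyst (k = 0.00120 M⁻¹ s⁻¹)
    free catalyst ⇌ dormant form (K = 0.990, k = 3.60 × 10⁻⁵ s⁻¹)

Birch has used its partner down to 6.02% of its charge at 10.0 h, with 65.6% of its substrate still present. Larch, at the other end, has 1.8% of its substrate left, which means an average making rate of 0.404 h⁻¹. Its remaining 93% of partner puts the leak at 1.24 h⁻¹. The ratio then gives 0.855% of target in larch, where the flask holds 0.805%.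

(The numbers in the tables come from a simulation with made-up constants.)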